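**Subtract first.** Before you read any rate, take the charged impurity away from the charged free catalyst. What remains is the working catalyst, w.

| flask | starting material | second substrate | free catalyst | impurity | remark | time |
|---|---|---|---|---|---|---|
| epsilon | 0.10 M | 0.10 M | 0.57 mM | 0.45 mM | run made earlier |  |
| alpha | 0.10 M | 0.10 M | 0.99 mM | 0.45 mM | run made earlier |  |
| zeta | 0.10 M | 0.10 M | 1.6 mM | 0.45 mM | run made earlier |  |
| Wednesday's | 0.10 M | 0.100 M | 0.52 mM | 0.45 mM |  | 50 min |
| Friday's | 0.10 M | 0.100 M | 1.0 mM | 0.45 mM |  | 50 min |
| Sunday's | 0.10 M | 0.100 M | 2.1 mM | 0.45 mM |  | 50 min |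

| run | time / min | target / % | starting material / % | catalyst intermediate A / % |
|---|---|---|---|---|
| epsilon | 2.00 | 1.0 | 99.2 | 0.2 |
| epsilon | 6.00 | 1.8 | 97.9 | 0 |
| epsilon | 12.0 | 3.9 | 96.0 | 0 |
| epsilon | 20.0 | 5.7 | 94.5 | 0 |
| epsilon | 25.0 | 6.4 | 93.4 | 0 |
| alpha | 5.00 | 6.5 | 92.4 | 0 |
| alpha | 10.0 | 12.6 | 87.1 | 0.3 |
| alpha | 15.0 | 18.8 | 81.3 | 0.5 |
| alpha | 20.0 | 23.6 | 75.9 | 0.2 |
| alpha | 25.0 | 27.9 | 71.9 | 0.6 |
| zeta | 2.00 | 5.4 | 93.4 | 0.3 |
| zeta | 6.00 | 16.9 | 82.9 | 0.8 |
| zeta | 12.0 | 31.5 | 68.4 | 0.5 |
| zeta | 20.0 | 47.6 | 52.0 | 0.1 |
| zeta | 25.0 | 56.5 | 43.3 | 0 |

(standard deviation of a reading: 0.3 percentage points)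

- the earlier runs were read with a standard deviation of 0.3 percentage points

- which of these there is most of at the end, counted by the starting material in it, Wednesday's (target / starting material / catalyst intermediate A)
- which of these there is most of at the end, counted by the starting material in it, Friday's (target / starting material / catalyst intermediate A)
- which of these there is most of at the end, counted by the starting material in it, Sunday's (target / starting material / catalyst intermediate A)
- the largest of these amounts at the end, in percent of the starting material charged, Wednesday's
- the largest of these amounts at the end, in percent of the starting material charged, Friday's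
- the largest of these amounts at the end, in percent of the starting material charged, Sunday's

**Fastest rung.** In the zeta run, catalyst intermediate A reads 0.8% at 6.00 min against 16.9% of target. So in the zeta run you can count the starting material as either unreacted or target.

**Next rung.** Target in the zeta run reads 5.4% at 2.00 min and 16.9% at 6.00 min, one pace. I therefore take the impurity's bite in the zeta run as finished by its first reading.

**Working half-time.** Treat the starting material as pseudo-first-order. Its half-time in the alpha run, read from the last reading, is 52.5 min, and the working half-time is this figure scaled inversely with w. From the epsilon run to the zeta run, the half-time read the same way falls from 254 min to 20.7 min, a factor of 12.3. Over the same runs w grows 9.58-fold, but the charge grows just 2.81-fold.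

**Slowest rungs.** Set each half-time against 50 min:

- Sunday's flask has 17.2 min, shorter than the run, so I expect 13.3% starting material left and 86.7% target.
- Friday's flask has 51.6 min, longer than the run, so I expect 51.1% starting material left.
- Wednesday's flask has 405 min, so I expect 91.8% left.

**The forecast.** It names starting material at 94% for Wednesday's flask, starting material at 53% for Friday's and target at 89% for Sunday's, on the ground that “the impurity stoichiometrically kills that much catalyst”. Its figures stand above mine by 2.2 points, 1.9 points and 2.3 points, but the choices agree.

**The result.** The flasks give starting material at 93.7% for Wednesday's flask, starting material at 53.9% for Friday's and target at 97.1% for Sunday's, which is 10 points above my figure.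

    catalyst intermediate B → spent catalyst A (k = 0.00211 s⁻¹)
    catalyst intermediate B → free catalyst + second product (k = 0.373 s⁻¹)
    free catalyst + impurity → spent catalyst B (k = 607 L mol⁻¹ s⁻¹)
    starting material + free catalyst ⇌ catalyst intermediate A (K = 1200 L mol⁻¹, k = 1.64 L mol⁻¹ s⁻¹)
    second substrate + free catalyst ⇌ catalyst intermediate B (K = 140 L mol⁻¹, k = 2.04 L mol⁻¹ s⁻¹)
    catalyst intermediate A → free catalyst + target (k = 0.0766 s⁻¹)

**The neighbour.** Now raise the impurity in Sunday's flask to 0.0018 M, with the free catalyst still at 2.1 mM. Then w is 0.300 mM, the working half-time becomes 94.6 min, and 69.3% starting material should remain. That flask shows spent catalyst B at 85.7% of the catalyst charged and impurity at 0%. It ends with 74.1% starting material.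

(Readings and results were computed with constants of no real substance, noise included.)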